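**Retrosynthetic overview**

1. Locants follow the eremophilane skeleton: ring A = C1–C2–C3–C4–C5–C10, ring B = C5–C6–C7–C8–C9–C10, and C11–C13 is the 2-propenyl unit on C7.
2. Last bonds: the C3–O ester (dienoic acid made separately), before it C7–C11 (aldol on a C7 α-silyloxy enolate, carbon entering anti to the C5 methyl) and C7–O (Rubottom oxidation).
3. Key disconnection C1–C10: an intramolecular Heck reaction of a (Z)-alkenyl iodide onto a 4,4-disubstituted cyclohex-2-enone closes ring A and leaves the C8(=O)–C9=C10–C1=C2 dienone.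
4. Enabling feature: in ring B, C10 is the β-carbon of the enone C8(=O)–C9=C10 and is tied through quaternary C5, C4 and C3 to the cis C1=C2 bond, the only unsaturation of ring A, so enone and alkenyl carbon meet in a 6-exo closure.
5. Ring order: ring B is present from the start (3-methylcyclohex-2-enone); C4–C5 comes from a Claisen rearrangement with transfer of chirality, C3 from a Felkin alkynylation; ring A is closed in the key step.

Key step: step 9

Assumptions: (R)-2-methylbutanoic acid (chiral pool), (tert-butyldimethylsilyloxy)acetaldehyde and 2-(triphenylphosphoranylidene)propanal are bought. Where a CIP descriptor changes between intermediates without a reaction at that centre, only the priorities have changed.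

**Step 1**
Reactants: 1 3-methylcyclohex-2-en-1-one
Product: 2 (S)-3-methylcyclohex-2-en-1-ol
Conditions: (R)-2-methyl-CBS-oxazaborolidine (10 mol %), catecholborane, toluene, −78 °C; aq. NaOH work-up
Reagents that add atoms: none
Why: Corey–Bakshi–Shibata reduction in which the alkenyl flank of the enone acts as the large group, so that the (R)-oxazaborolidine should deliver hydride to the face that gives the (S)-carbinol, the centre that later controls C5.

**Step 2**
Reactants: 2 (S)-3-methylcyclohex-2-en-1-ol; 3 allyl bromide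
Product: 4 (S)-1-methyl-3-(prop-2-en-1-yloxy)cyclohex-1-ene
Conditions: NaH, Bu4NI (cat.), THF, 0 °C to rt
Reagents that add atoms: none
Why: Williamson ether synthesis on the sodium alkoxide, which does not touch the carbinol stereocentre.

**Step 3**
Reactants: 4 (S)-1-methyl-3-(prop-2-en-1-yloxy)cyclohex-1-ene
Product: 5 (S)-1-methyl-3-[(Z)-prop-1-en-1-yloxy]cyclohex-1-ene
Conditions: KOt-Bu (0.3 equiv), DMSO, 25–40 °C
Reagents that add atoms: none
Why: Base-mediated allyl-to-propenyl ether isomerisation, which runs through the cis-oxyallyl anion and is known to give (Z)-1-propenyl ethers, the exocyclic O–CH2 protons being removed in preference to the hindered ring C–H.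

**Step 4**
Reactants: 5 (S)-1-methyl-3-[(Z)-prop-1-en-1-yloxy]cyclohex-1-ene
Product: 6 (S)-2-[(R)-1-methylcyclohex-2-en-1-yl]propanal
Conditions: xylenes, K2CO3 (trace), sealed tube, 150 °C
Reagents that add atoms: none
Why: Claisen rearrangement in which the C4–C5 bond forms suprafacially on the face of the departing oxygen, which fixes quaternary C5, while the chair transition state with the (Z)-methyl turned away from the ring should set C4 so that the two methyl groups end cis on ring A.

**Step 5**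
Reactants: 6 (S)-2-[(R)-1-methylcyclohex-2-en-1-yl]propanal; 7 ethynylmagnesium bromide
Product: 8 (3R,4S)-4-[(R)-1-methylcyclohex-2-en-1-yl]pent-1-yn-3-ol
Conditions: THF, −78 to −40 °C; aq. NH4Cl
Reagents that add atoms: none
Why: Felkin–Anh addition of the alkynyl Grignard reagent, with quaternary C5 as the large group anti to the incoming nucleophile, should set the C3 carbinol in the configuration of the target.

**Step 6**
Reactants: 8 (3R,4S)-4-[(R)-1-methylcyclohex-2-en-1-yl]pent-1-yn-3-ol
Product: 10 (3R,4S,Z)-1-iodo-4-[(R)-1-methylcyclohex-2-en-1-yl]pent-1-en-3-ol, via sodium alkenylalanate 9 (not isolated)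
Conditions: NaAlH2(OCH2CH2OMe)2 (Red-Al), THF, 0 °C to rt; then I2, THF, −78 °C; aq. KNaC4H4O6 work-up
Reagents that add atoms: iodine, [I][I]; sodium bis(2-methoxyethoxy)aluminium dihydride, [Na+].[AlH2-](OCCOC)OCCOC (its aluminium and alkoxide groups stay only in intermediate 9)
Why: Hydroxyl-directed trans-hydroalumination of the propargylic alkoxide places aluminium on the terminal carbon cis to the carbinol carbon in a five-membered alanate, and iodinolysis with retention should give the (Z)-alkenyl iodide.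

**Step 7**
Reactants: 10 (3R,4S,Z)-1-iodo-4-[(R)-1-methylcyclohex-2-en-1-yl]pent-1-en-3-ol
Product: 11 tert-butyl{[(3R,4S,Z)-1-iodo-4-[(R)-1-methylcyclohex-2-en-1-yl]pent-1-en-3-yl]oxy}dimethylsilane
Conditions: TBSOTf, 2,6-lutidine, CH2Cl2, −78 to 0 °C
Reagents that add atoms: tert-butyldimethylsilyl trifluoromethanesulfonate, CC(C)(C)[Si](C)(C)OS(=O)(=O)C(F)(F)F
Why: Silylation of the hindered secondary allylic alcohol with the silyl triflate gives an ether that should survive the oxidation, palladium and amide-base steps that follow.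

**Step 8**
Reactants: 11 tert-butyl{[(3R,4S,Z)-1-iodo-4-[(R)-1-methylcyclohex-2-en-1-yl]pent-1-en-3-yl]oxy}dimethylsilane
Product: 12 (R)-4-[(2S,3R,4Z)-3-{[tert-butyl(dimethyl)silyl]oxy}-5-iodopent-4-en-2-yl]-4-methylcyclohex-2-en-1-one
Conditions: CrO3, 3,5-dimethylpyrazole, CH2Cl2, −20 °C
Reagents that add atoms: chromium trioxide, O=[Cr](=O)=O
Why: Allylic oxidation with the CrO3–3,5-dimethylpyrazole complex, in which C8 is the only allylic methylene of the ring alkene because the other allylic carbon is quaternary C5, so that the 4,4-disubstituted cyclohex-2-enone should form while the electron-poor iodoalkene is left alone.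

**Step 9**
Reactants: 12 (R)-4-[(2S,3R,4Z)-3-{[tert-butyl(dimethyl)silyl]oxy}-5-iodopent-4-en-2-yl]-4-methylcyclohex-2-en-1-one
Product: 13 (4aS,5S,6S)-6-{[tert-butyl(dimethyl)silyl]oxy}-4a,5-dimethyl-4,4a,5,6-tetrahydronaphthalen-2(3H)-one
Conditions: Pd(OAc)2 (10 mol %), PPh3 (25 mol %), Ag2CO3 (2 equiv), MeCN, 80 °C
Reagents that add atoms: none
Why: Zerovalent palladium formed in situ inserts into the C1–I bond with retention of the (Z)-geometry, the alkenylpalladium adds syn across C9=C10 so that C1 bonds to C10 (the enone β-carbon) and palladium sits on C9, the C-bound palladium enolate equilibrates through its O-bound form to the face syn to H-10, and syn β-hydride elimination returns the enone as the C8(=O)–C9=C10–C1=C2 dienone. The closest known reaction type is the intramolecular Mizoroki–Heck alkenylation of cyclic enones that gives β-substituted enones instead of conjugate-addition products. Ring A is closed in the 6-exo-trig mode (C1 onto C10, with C9 outside the new ring). No new stereocentre survives, because C10 ends sp2, and C3, C4 and C5 are not touched. The step needs 6-exo over 7-endo closure, secured by the tether through quaternary C5 and by the polarisation of the enone, and it needs elimination over reduction of the palladium enolate, secured by Ag2CO3 as a halide-abstracting base in the absence of any hydride donor; the cis relation of iodine and C3 made in step 6 is what lets C1 reach C10.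

**Step 10**
Reactants: 13 (4aS,5S,6S)-6-{[tert-butyl(dimethyl)silyl]oxy}-4a,5-dimethyl-4,4a,5,6-tetrahydronaphthalen-2(3H)-one
Product: 16 (4aS,5S,6S)-3,6-bis{[tert-butyl(dimethyl)silyl]oxy}-4a,5-dimethyl-4,4a,5,6-tetrahydronaphthalen-2(3H)-one as a mixture of C3 epimers, via silyl dienol ether 14 (not isolated), via silyloxy oxirane 15 (not isolated)
Conditions: LiN(i-Pr)2 (LDA), THF, −78 °C; TBSOTf; then dimethyldioxirane, acetone/CH2Cl2, −40 °C to rt
Reagents that add atoms: tert-butyldimethylsilyl trifluoromethanesulfonate, CC(C)(C)[Si](C)(C)OS(=O)(=O)C(F)(F)F; dimethyldioxirane, CC1(C)OO1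
Why: Rubottom oxidation in which kinetic α′-deprotonation at C7 gives the cross-conjugated dienolate, O-silylation, epoxidation of the electron-rich enol ether and 1,4-silyl shift should give the α-silyloxy ketone, whose C7 configuration does not matter because the centre is enolised again in step 11.

**Step 11**
Reactants: 16 (4aS,5S,6S)-3,6-bis{[tert-butyl(dimethyl)silyl]oxy}-4a,5-dimethyl-4,4a,5,6-tetrahydronaphthalen-2(3H)-one; 17 (tert-butyldimethylsilyloxy)acetaldehyde
Product: 18 (3S,4aS,5S,6S)-3,6-bis{[tert-butyl(dimethyl)silyl]oxy}-3-(2-{[tert-butyl(dimethyl)silyl]oxy}-1-hydroxyethyl)-4a,5-dimethyl-4,4a,5,6-tetrahydronaphthalen-2(3H)-one (carbinol epimers)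
Conditions: LiN(i-Pr)2, THF, −78 to −40 °C; then 17, −78 °C; AcOH quench at −78 °C
Reagents that add atoms: none
Why: Aldol addition of the tetrasubstituted lithium enolate, in which the aldehyde should approach C7 on the ring-B face opposite the axial C5 methyl group, so that the new carbon substituent ends trans and the oxygen cis to that methyl as in the target, while the carbinol centre at C11 is removed in step 12.

**Step 12**
Reactants: 18 (3S,4aS,5S,6S)-3,6-bis{[tert-butyl(dimethyl)silyl]oxy}-3-(2-{[tert-butyl(dimethyl)silyl]oxy}-1-hydroxyethyl)-4a,5-dimethyl-4,4a,5,6-tetrahydronaphthalen-2(3H)-one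
Product: 19 (3R,4aS,5S,6S)-3,6-bis{[tert-butyl(dimethyl)silyl]oxy}-3-({[tert-butyl(dimethyl)silyl]oxy}acetyl)-4a,5-dimethyl-4,4a,5,6-tetrahydronaphthalen-2(3H)-one
Conditions: Dess–Martin periodinane, NaHCO3, CH2Cl2, 0 °C to rt
Reagents that add atoms: none
Why: Dess–Martin oxidation of the hindered secondary alcohol under buffered, non-basic conditions that should avoid retro-aldol cleavage and silyl migration.

**Step 13**
Reactants: 19 (3R,4aS,5S,6S)-3,6-bis{[tert-butyl(dimethyl)silyl]oxy}-3-({[tert-butyl(dimethyl)silyl]oxy}acetyl)-4a,5-dimethyl-4,4a,5,6-tetrahydronaphthalen-2(3H)-one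
Product: 20 (3S,4aS,5S,6S)-3,6-bis{[tert-butyl(dimethyl)silyl]oxy}-3-(3-{[tert-butyl(dimethyl)silyl]oxy}prop-1-en-2-yl)-4a,5-dimethyl-4,4a,5,6-tetrahydronaphthalen-2(3H)-one
Conditions: Cp2Ti(μ-Cl)(μ-CH2)AlMe2 (Tebbe reagent, 1.2 equiv), pyridine, THF/toluene, −40 to 0 °C
Reagents that add atoms: Tebbe reagent, C[Al-]1(C)C[Ti](C2C=CC=C2)(C2C=CC=C2)[Cl+]1
Why: Tebbe methylenation, which is not basic and tolerates hindered ketones, should take the isolated, α-oxygenated C11 ketone in preference to the cross-conjugated and less electrophilic C8 carbonyl.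

**Step 14**
Reactants: 20 (3S,4aS,5S,6S)-3,6-bis{[tert-butyl(dimethyl)silyl]oxy}-3-(3-{[tert-butyl(dimethyl)silyl]oxy}prop-1-en-2-yl)-4a,5-dimethyl-4,4a,5,6-tetrahydronaphthalen-2(3H)-one
Product: 21 (3S,4aS,5S,6S)-3,6-dihydroxy-3-(3-hydroxyprop-1-en-2-yl)-4a,5-dimethyl-4,4a,5,6-tetrahydronaphthalen-2(3H)-one
Conditions: HF·pyridine, pyridine, THF, 0 °C to rt
Reagents that add atoms: none
Why: Fluoride-driven cleavage of the three silyl ethers (strong Si–F bond) under buffered conditions that the dienone and the tertiary α-ketol should tolerate.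

**Step 15**
Reactants: 21 (3S,4aS,5S,6S)-3,6-dihydroxy-3-(3-hydroxyprop-1-en-2-yl)-4a,5-dimethyl-4,4a,5,6-tetrahydronaphthalen-2(3H)-one
Product: 22 (3S,4aS,5S,6S)-3-[3-(acetyloxy)prop-1-en-2-yl]-3,6-dihydroxy-4a,5-dimethyl-4,4a,5,6-tetrahydronaphthalen-2(3H)-one
Conditions: AcCl (1.05 equiv), 2,4,6-collidine, CH2Cl2, −78 °C
Reagents that add atoms: acetyl chloride, CC(Cl)=O
Why: Selective acylation of the unhindered primary allylic alcohol at low temperature with a hindered base, the secondary C3 hydroxyl next to the C4 methyl and the tertiary C7 hydroxyl reacting much more slowly.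

**Step 16**
Reactants: 23 (R)-2-methylbutanoic acid
Product: 24 (R)-N-methoxy-N,2-dimethylbutanamide
Conditions: 1,1'-carbonyldiimidazole, CH2Cl2, 0 °C; then MeNH(OMe)·HCl, rt
Reagents that add atoms: N,O-dimethylhydroxylamine hydrochloride, CNOC.Cl
Why: Weinreb amide formation through the acyl imidazole, mild enough to keep the α-stereocentre.

**Step 17**
Reactants: 24 (R)-N-methoxy-N,2-dimethylbutanamide; 25 2-(triphenylphosphoranylidene)propanal
Product: 27 (R,E)-2,4-dimethylhex-2-enal, via (R)-2-methylbutanal 26 (not isolated)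
Conditions: i-Bu2AlH, CH2Cl2, −78 °C; aq. KNaC4H4O6 work-up; dried solution treated with 25, toluene, 80 °C
Reagents that add atoms: none
Why: Reduction of the Weinreb amide stops at the aldehyde through the chelated aluminium hemiaminal, and the Wittig reaction with the stabilised formyl ylide should give the (E)-trisubstituted enal without exposing the labile α-chiral aldehyde to strong base.

**Step 18**
Reactants: 27 (R,E)-2,4-dimethylhex-2-enal; 28 triethyl phosphonoacetate
Product: 29 ethyl (2E,4E,6R)-4,6-dimethylocta-2,4-dienoate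
Conditions: NaH, THF, 0 °C to rt
Reagents that add atoms: none
Why: Horner–Wadsworth–Emmons olefination with the stabilised phosphonate anion, which should give the (E)-enoate.

**Step 19**
Reactants: 29 ethyl (2E,4E,6R)-4,6-dimethylocta-2,4-dienoate
Product: 30 (2E,4E,6R)-4,6-dimethylocta-2,4-dienoic acid
Conditions: LiOH, THF/MeOH/H2O, rt; then 1 M HCl
Reagents that add atoms: lithium hydroxide, [Li+].[OH-]
Why: Saponification of the ethyl ester under conditions in which the remote C6 stereocentre is not acidic.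

**Step 20**
Reactants: 22 (3S,4aS,5S,6S)-3-[3-(acetyloxy)prop-1-en-2-yl]-3,6-dihydroxy-4a,5-dimethyl-4,4a,5,6-tetrahydronaphthalen-2(3H)-one; 30 (2E,4E,6R)-4,6-dimethylocta-2,4-dienoic acid
Product: 32 (1S,2S,7S,8aS)-7-[3-(acetyloxy)prop-1-en-2-yl]-7-hydroxy-1,8a-dimethyl-6-oxo-1,2,6,7,8,8a-hexahydronaphthalen-2-yl (2E,4E,6R)-4,6-dimethylocta-2,4-dienoate (target), via mixed anhydride 31 (not isolated)
Conditions: 2,4,6-trichlorobenzoyl chloride, Et3N, THF, rt; then 22, DMAP, toluene, rt
Reagents that add atoms: 2,4,6-trichlorobenzoyl chloride, O=C(Cl)c1c(Cl)cc(Cl)cc1Cl (its acyl group stays only in intermediate 31)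
Why: Yamaguchi esterification through the mixed anhydride, in which only the secondary C3 hydroxyl should be acylated because the tertiary C7 hydroxyl is inert, and no stereocentre is affected.

**Compound list**

1 | 3-methylcyclohex-2-en-1-one | CC1=CC(=O)CCC1 | starting material
2 | (S)-3-methylcyclohex-2-en-1-ol | O[C@@H]1C=C(C)CCC1 | intermediate
3 | allyl bromide | C=CCBr | starting material
4 | (S)-1-methyl-3-(prop-2-en-1-yloxy)cyclohex-1-ene | C=CCO[C@@H]1C=C(C)CCC1 | intermediate
5 | (S)-1-methyl-3-[(Z)-prop-1-en-1-yloxy]cyclohex-1-ene | C/C=C\O[C@@H]1C=C(C)CCC1 | intermediate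
6 | (S)-2-[(R)-1-methylcyclohex-2-en-1-yl]propanal | C[C@@]1(C=CCCC1)[C@H](C)C=O | intermediate
7 | ethynylmagnesium bromide | C#C[Mg]Br | starting material
8 | (3R,4S)-4-[(R)-1-methylcyclohex-2-en-1-yl]pent-1-yn-3-ol | C[C@@]1(C=CCCC1)[C@H](C)[C@@H](O)C#C | intermediate
9 | sodium alkenylalanate (five-membered ring O–Al–C1=C2–C3, two 2-methoxyethoxide groups on aluminium) | C[C@@]1(C=CCCC1)[C@H](C)[C@H]2O[Al-](OCCOC)(OCCOC)C=C2.[Na+] | intermediate
10 | (3R,4S,Z)-1-iodo-4-[(R)-1-methylcyclohex-2-en-1-yl]pent-1-en-3-ol | C[C@@]1(C=CCCC1)[C@H](C)[C@@H](O)/C=C\I | intermediate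
11 | tert-butyl{[(3R,4S,Z)-1-iodo-4-[(R)-1-methylcyclohex-2-en-1-yl]pent-1-en-3-yl]oxy}dimethylsilane | C[C@@]1(C=CCCC1)[C@H](C)[C@@H](O[Si](C)(C)C(C)(C)C)/C=C\I | intermediate
12 | (R)-4-[(2S,3R,4Z)-3-{[tert-butyl(dimethyl)silyl]oxy}-5-iodopent-4-en-2-yl]-4-methylcyclohex-2-en-1-one | O=C1CC[C@](C)(C=C1)[C@H](C)[C@@H](O[Si](C)(C)C(C)(C)C)/C=C\I | intermediate
13 | (4aS,5S,6S)-6-{[tert-butyl(dimethyl)silyl]oxy}-4a,5-dimethyl-4,4a,5,6-tetrahydronaphthalen-2(3H)-one | O=C1CC[C@]2(C)C(=C1)C=C[C@H](O[Si](C)(C)C(C)(C)C)[C@H]2C | intermediate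
14 | (4aS,5S,6S)-2,6-bis{[tert-butyl(dimethyl)silyl]oxy}-4a,5-dimethyl-4,4a,5,6-tetrahydronaphthalene (silyl dienol ether) | CC(C)(C)[Si](C)(C)OC1=CC[C@]2(C)C(=C1)C=C[C@H](O[Si](C)(C)C(C)(C)C)[C@H]2C | intermediate
15 | 2,3-epoxide of 14 (silyloxy oxirane, epoxide face not defined) | CC(C)(C)[Si](C)(C)OC12OC1C[C@]3(C)C(=C2)C=C[C@H](O[Si](C)(C)C(C)(C)C)[C@H]3C | intermediate
16 | (4aS,5S,6S)-3,6-bis{[tert-butyl(dimethyl)silyl]oxy}-4a,5-dimethyl-4,4a,5,6-tetrahydronaphthalen-2(3H)-one (C3 epimers) | O=C1C(O[Si](C)(C)C(C)(C)C)C[C@]2(C)C(=C1)C=C[C@H](O[Si](C)(C)C(C)(C)C)[C@H]2C | intermediate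
17 | (tert-butyldimethylsilyloxy)acetaldehyde | O=CCO[Si](C)(C)C(C)(C)C | starting material
18 | (3S,4aS,5S,6S)-3,6-bis{[tert-butyl(dimethyl)silyl]oxy}-3-(2-{[tert-butyl(dimethyl)silyl]oxy}-1-hydroxyethyl)-4a,5-dimethyl-4,4a,5,6-tetrahydronaphthalen-2(3H)-one (carbinol epimers) | O=C1[C@@](O[Si](C)(C)C(C)(C)C)(C(O)CO[Si](C)(C)C(C)(C)C)C[C@]2(C)C(=C1)C=C[C@H](O[Si](C)(C)C(C)(C)C)[C@H]2C | intermediate
19 | (3R,4aS,5S,6S)-3,6-bis{[tert-butyl(dimethyl)silyl]oxy}-3-({[tert-butyl(dimethyl)silyl]oxy}acetyl)-4a,5-dimethyl-4,4a,5,6-tetrahydronaphthalen-2(3H)-one | O=C1[C@@](O[Si](C)(C)C(C)(C)C)(C(=O)CO[Si](C)(C)C(C)(C)C)C[C@]2(C)C(=C1)C=C[C@H](O[Si](C)(C)C(C)(C)C)[C@H]2C | intermediate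
20 | (3S,4aS,5S,6S)-3,6-bis{[tert-butyl(dimethyl)silyl]oxy}-3-(3-{[tert-butyl(dimethyl)silyl]oxy}prop-1-en-2-yl)-4a,5-dimethyl-4,4a,5,6-tetrahydronaphthalen-2(3H)-one | C=C(CO[Si](C)(C)C(C)(C)C)[C@@]1(O[Si](C)(C)C(C)(C)C)C[C@]2(C)C(=CC1=O)C=C[C@H](O[Si](C)(C)C(C)(C)C)[C@H]2C | intermediate
21 | (3S,4aS,5S,6S)-3,6-dihydroxy-3-(3-hydroxyprop-1-en-2-yl)-4a,5-dimethyl-4,4a,5,6-tetrahydronaphthalen-2(3H)-one | C=C(CO)[C@@]1(O)C[C@]2(C)C(=CC1=O)C=C[C@H](O)[C@H]2C | intermediate
22 | (3S,4aS,5S,6S)-3-[3-(acetyloxy)prop-1-en-2-yl]-3,6-dihydroxy-4a,5-dimethyl-4,4a,5,6-tetrahydronaphthalen-2(3H)-one | C=C(COC(C)=O)[C@@]1(O)C[C@]2(C)C(=CC1=O)C=C[C@H](O)[C@H]2C | intermediate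
23 | (R)-2-methylbutanoic acid | CC[C@@H](C)C(=O)O | starting material
24 | (R)-N-methoxy-N,2-dimethylbutanamide | CC[C@@H](C)C(=O)N(C)OC | intermediate
25 | 2-(triphenylphosphoranylidene)propanal | CC(C=O)=P(c1ccccc1)(c1ccccc1)c1ccccc1 | starting material
26 | (R)-2-methylbutanal | CC[C@@H](C)C=O | intermediate
27 | (R,E)-2,4-dimethylhex-2-enal | CC[C@@H](C)/C=C(\C)C=O | intermediate
28 | triethyl phosphonoacetate | CCOC(=O)CP(=O)(OCC)OCC | starting material
29 | ethyl (2E,4E,6R)-4,6-dimethylocta-2,4-dienoate | CC[C@@H](C)/C=C(\C)/C=C/C(=O)OCC | intermediate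
30 | (2E,4E,6R)-4,6-dimethylocta-2,4-dienoic acid | CC[C@@H](C)/C=C(\C)/C=C/C(=O)O | intermediate
31 | (2E,4E,6R)-4,6-dimethylocta-2,4-dienoic 2,4,6-trichlorobenzoic anhydride | CC[C@@H](C)/C=C(\C)/C=C/C(=O)OC(=O)c1c(Cl)cc(Cl)cc1Cl | intermediate
32 | (1S,2S,7S,8aS)-7-[3-(acetyloxy)prop-1-en-2-yl]-7-hydroxy-1,8a-dimethyl-6-oxo-1,2,6,7,8,8a-hexahydronaphthalen-2-yl (2E,4E,6R)-4,6-dimethylocta-2,4-dienoate | C=C(COC(C)=O)[C@@]1(O)C[C@]2(C)C(=CC1=O)C=C[C@H](OC(=O)/C=C/C(C)=C/[C@H](C)CC)[C@H]2C | target

**Step count and risks**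

Total step count: 20 (steps 1–15 and 20 in the main line, steps 16–19 for the acid). Longest linear sequence: 16 steps (steps 1–15, then step 20).

Steps most likely to fail:

Step 9 (key step). The palladium enolate formed after ring closure may be protonated or reduced before it can epimerise and undergo β-hydride elimination, so that the enone is not regenerated, or the alkenylpalladium may decompose before the hindered insertion next to quaternary C5. The fallback sets out from 12 and separates ring closure from re-oxidation. Nickel-catalysed reductive conjugate addition of the alkenyl iodide to the enone with in situ silylation (NiCl2·DME, neocuproine, Mn powder, Et3SiCl, DMF, rt) should give the cis-fused triethylsilyl enol ether F1, in which the double bond is fixed between C8 and C9. Saegusa–Ito oxidation (Pd(OAc)2, O2, DMSO, 50 °C) then introduces C9=C10 without regiochemical choice and comes back to 13.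

Step 4. The chair and boat transition states of the sigmatropic shift may not be discriminated well enough on the cyclohexenyl framework, which would erode the configuration at C4, and the allylic ether may ionise at the temperature needed. The fallback sets out from 2 and sets C4 by an auxiliary instead of by the rearrangement. Vinyl exchange (ethyl vinyl ether, Hg(OAc)2 cat., reflux) gives (S)-3-(ethenyloxy)-1-methylcyclohex-1-ene F2, whose Claisen rearrangement (xylenes, 140 °C) sets C5 alone and gives (S)-2-(1-methylcyclohex-2-en-1-yl)acetaldehyde F3. Condensation with (R)-1-amino-2-(methoxymethyl)pyrrolidine (RAMP) gives the RAMP hydrazone F4. Enders alkylation (LiN(i-Pr)2, THF, 0 °C; MeI, −100 °C) should give the C4-methylated hydrazone F5 under control of the auxiliary. Cleavage with aqueous oxalic acid/ether comes back to 6.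

Step 13. The methylenating reagent may not distinguish the C11 ketone from the C8 carbonyl, or the 1,3-dicarbonyl may cleave or enolise instead of reacting. The fallback sets out from 16 and makes the methylene group by elimination, so that steps 11–13 are replaced. The lithium enolate of 16 (LiN(i-Pr)2, THF, −78 °C, anhydrous CeCl3 if needed) is added to 1-[(tert-butyldimethylsilyl)oxy]propan-2-one to give the tertiary aldol F6, with the carbon substituent again entering anti to the C5 methyl. Syn-elimination with methyl N-(triethylammoniosulfonyl)carbamate (Burgess reagent, toluene, 50 °C) toward the methyl group comes back to 20.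

**Further compounds**

F1 | step 9 | cis-fused triethylsilyl enol ether of the conjugate-addition product (C8–OSiEt3, C8=C9, H-10 cis to the C5 methyl, C3 silyl ether kept) | CC[Si](CC)(CC)OC1=C[C@@H]2C=C[C@H](O[Si](C)(C)C(C)(C)C)[C@@H](C)[C@]2(C)CC1
F2 | step 4 | (S)-3-(ethenyloxy)-1-methylcyclohex-1-ene | C=CO[C@@H]1C=C(C)CCC1
F3 | step 4 | (S)-2-(1-methylcyclohex-2-en-1-yl)acetaldehyde | C[C@@]1(C=CCCC1)CC=O
F4 | step 4 | (R)-2-(methoxymethyl)-N-{(E)-2-[(S)-1-methylcyclohex-2-en-1-yl]ethylidene}pyrrolidin-1-amine | COC[C@H]1CCCN1/N=C/C[C@@]2(C)C=CCCC2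
F5 | step 4 | (R)-2-(methoxymethyl)-N-{(1E,2S)-2-[(R)-1-methylcyclohex-2-en-1-yl]propylidene}pyrrolidin-1-amine | COC[C@H]1CCCN1/N=C/[C@@H](C)[C@@]2(C)C=CCCC2
F6 | step 13 | (3S,4aS,5S,6S)-3,6-bis{[tert-butyl(dimethyl)silyl]oxy}-3-(1-{[tert-butyl(dimethyl)silyl]oxy}-2-hydroxypropan-2-yl)-4a,5-dimethyl-4,4a,5,6-tetrahydronaphthalen-2(3H)-one (carbinol epimers) | O=C1[C@@](O[Si](C)(C)C(C)(C)C)(C(C)(O)CO[Si](C)(C)C(C)(C)C)C[C@]2(C)C(=C1)C=C[C@H](O[Si](C)(C)C(C)(C)C)[C@H]2C
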